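**Retrosynthetic overview**
1. Target ⇒ tricyclic bromo-oxocene. The oxirane is the last ring, made by outer-face epoxidation of the 13Z ring olefin.
2. Bromo-oxocene ⇒ (2Z,6E,10E)-geranylgeraniol. One enantioselective bromonium-initiated tricyclisation closes ring A, then ring B, then the eight-membered ether (C15–OH traps the C8 cation), setting five stereocentres.
3. (2Z,6E,10E)-Geranylgeraniol ⇒ C20 2-ynoate, by syn-carbocupration (sets 2Z) and ester reduction.
4. 2-Ynoate ⇒ (2E,6E)-farnesyl bromide + propargyl bromide (as its dianion) + methyl chloroformate, joined in one flask.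
5. Ring order: A → B → oxocane (one step) → oxirane.

Assumption: cyclised compounds carry labdane numbering (C3 = CHBr, C8 = ether carbon, C13/C14 = oxirane carbons, C15 = OCH2), and the catalyst of step 4 is chosen as the antipode giving the 3R series; the first run checks the sense.

**Step 1**
Reactants: 1 (2E,6E)-farnesyl bromide; 2 propargyl bromide
Product: 5 methyl (6E,10E)-7,11,15-trimethylhexadeca-6,10,14-trien-2-ynoate, via 1,3-dilithiopropyne 3 (not isolated), via lithium enyne acetylide 4 (not isolated)
Conditions: 2 (1.5 equiv), n-BuLi (3.0 equiv), TMEDA, Et2O/hexane, −78 °C; then 1, −78 → 0 °C; then ClCO2Me, −78 °C → rt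
Reagents that add atoms: methyl chloroformate, COC(=O)Cl
Why: The propargyl dianion is alkylated at its sp3 carbon by the primary allylic bromide (SN2, no new stereocentre, both E olefins untouched), and the remaining lithium acetylide is acylated in the same flask by the chloroformate (acetylide acylation).

**Step 2**
Reactants: 5 methyl (6E,10E)-7,11,15-trimethylhexadeca-6,10,14-trien-2-ynoate
Product: 7 methyl (2Z,6E,10E)-3,7,11,15-tetramethylhexadeca-2,6,10,14-tetraenoate, via lithium vinylcuprate adduct 6 (not isolated)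
Conditions: Me2CuLi (1.5 equiv, from CuI + 2 MeLi), THF, −78 °C; MeOH then aq. NH4Cl at −78 °C
Reagents that add atoms: lithium dimethylcuprate, [Li+].C[Cu-]C
Why: Organocuprate 1,4-addition to the alkynoate is a syn-carbocupration at −78 °C, so methyl and copper end up cis and protonation with retention leaves the chain cis to the ester, which is the 2Z trisubstituted olefin.

**Step 3**
Reactants: 7 methyl (2Z,6E,10E)-3,7,11,15-tetramethylhexadeca-2,6,10,14-tetraenoate
Product: 8 (2Z,6E,10E)-3,7,11,15-tetramethylhexadeca-2,6,10,14-tetraen-1-ol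
Conditions: i-Bu2AlH (2.5 equiv), CH2Cl2, −78 → 0 °C; aq. potassium sodium tartrate
Reagents that add atoms: none
Why: 1,2-Reduction of the enoate by the aluminium hydride (ester reduction) gives the allylic alcohol without touching any olefin geometry.

**Step 4**
Reactants: 8 (2Z,6E,10E)-3,7,11,15-tetramethylhexadeca-2,6,10,14-tetraen-1-ol
Product: 10 (3R,5S,8S,9S,10R,13Z)-3-bromo-8,15-epoxylabd-13-ene, via bicyclic C8 carbocation 9 (not isolated)
Conditions: DBDMH (0.55 equiv), 3,3′-bis(2,4,6-triisopropylphenyl)-1,1′-binaphthalene-2,2′-diyl N-(trifluoromethylsulfonyl)thiophosphoramide (10 mol %, the antipode that gives the 3R product), 4 Å MS, toluene/CH2Cl2 3:1, −90 → −70 °C; Et3N, then aq. Na2S2O3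
Reagents that add atoms: 1,3-dibromo-5,5-dimethylhydantoin (DBDMH), CC1(C)N(Br)C(=O)N(Br)C1=O
Why: Proposed new method: the thiophosphoramide sulfur carries Br+ from DBDMH to one enantioface of the terminal, most accessible and most electron-rich olefin (sets C3); chair–chair antiperiplanar additions across the 10E and 6E olefins close rings A and B (set C5, C10, C9); and the tertiary C8 cation 9 is captured, on the face anti to the new C9–C10 bond, by the C15 hydroxyl that the 13Z olefin holds beneath that face, giving the equatorial C8–O bond and the trans-fused oxocene (sets C8); the closest known reaction types are the catalytic enantioselective bromonium polyene cyclisation of homogeranyl arenes with this catalyst class and the hydroxyl-terminated brominative cyclisations that close the seven-membered oxepane of aplysistatin-type targets.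

**Step 5**
Reactants: 10 (3R,5S,8S,9S,10R,13Z)-3-bromo-8,15-epoxylabd-13-ene
Product: 11 (3R,5S,8S,9S,10R,13S,14R)-3-bromo-8,15:13,14-diepoxylabdane (CNP0311742.1)
Conditions: mCPBA (1.2 equiv), NaHCO3, CH2Cl2, 0 °C
Reagents that add atoms: 3-chloroperoxybenzoic acid (mCPBA), O=C(OO)c1cccc(Cl)c1
Why: Prilezhaev epoxidation of the only olefin: the oxocene folds under the ring-B face opposite the axial C8 and C10 methyls (the other fold costs two syn-pentane contacts), axial H9 blocks the inner olefin face, and peracid attack on the exposed outer face gives the cis (13S,14R) oxirane.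

**Compound list**
1 | (2E,6E)-farnesyl bromide | CC(C)=CCC/C(C)=C/CC/C(C)=C/CBr | starting material
2 | propargyl bromide | C#CCBr | starting material
3 | 1,3-dilithiopropyne | [Li]CC#C[Li] | intermediate (not isolated)
4 | lithium (5E,9E)-6,10,14-trimethylpentadeca-5,9,13-trien-1-yn-1-ide (lithium enyne acetylide) | CC(C)=CCC/C(C)=C/CC/C(C)=C/CCC#C[Li] | intermediate (not isolated)
5 | methyl (6E,10E)-7,11,15-trimethylhexadeca-6,10,14-trien-2-ynoate | CC(C)=CCC/C(C)=C/CC/C(C)=C/CCC#CC(=O)OC | intermediate
6 | lithium methyl(vinyl)cuprate adduct of 5 (Cu on C2, cis to the new C3 methyl) | CC(C)=CCC/C(C)=C/CC/C(C)=C/CC/C(C)=C(/[Cu-]C)C(=O)OC.[Li+] | intermediate (not isolated)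
7 | methyl (2Z,6E,10E)-3,7,11,15-tetramethylhexadeca-2,6,10,14-tetraenoate | CC(C)=CCC/C(C)=C/CC/C(C)=C/CC/C(C)=C\C(=O)OC | intermediate
8 | (2Z,6E,10E)-3,7,11,15-tetramethylhexadeca-2,6,10,14-tetraen-1-ol (geranylnerol) | CC(C)=CCC/C(C)=C/CC/C(C)=C/CC/C(C)=C\CO | intermediate
9 | bicyclic C8 carbocation (rings A and B closed, 3-bromo, Z-allylic alcohol side chain on C9) | CC1(C)[C@H](Br)CC[C@]2(C)[C@@H]1CC[C+](C)[C@H]2CC/C(C)=C\CO | intermediate (not isolated)
10 | (3R,5S,8S,9S,10R,13Z)-3-bromo-8,15-epoxylabd-13-ene (trans-fused bromodecalin–oxocene) | CC1(C)[C@H](Br)CC[C@]2(C)[C@@H]1CC[C@]1(C)OC/C=C(C)\CC[C@@H]21 | intermediate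
11 | (3R,5S,8S,9S,10R,13S,14R)-3-bromo-8,15:13,14-diepoxylabdane | CC1(C)[C@H](Br)CC[C@]2(C)[C@@H]1CC[C@]1(C)OC[C@H]3O[C@@]3(C)CC[C@@H]21 | target

**Totals**
Total steps: 5. Longest linear sequence: 5 (1 → 5 → 7 → 8 → 10 → 11).

**Three steps most likely to fail**

Step 4 is the most likely to fail. The eight-membered oxygen capture competes with proton loss to Δ7/Δ8(17) olefins and with carbocyclisation through the 13Z olefin, and the enantioselectivity on this substrate is untested. The fallback sets out from 1 and comes back at 10. It ends the cascade with a ketone oxygen through a six-membered transition state and closes the oxocene afterwards by ring-closing metathesis. Compound 1 alkylates the sodium enolate of ethyl acetoacetate (NaOEt, EtOH) to give ethyl (4E,8E)-2-acetyl-5,9,13-trimethyltetradeca-4,8,12-trienoate F1. Saponification and decarboxylation (aq. NaOH, then H3O+, warm) give (5E,9E)-farnesylacetone F2. The catalyst system of step 4, with the appropriate thiophosphoramide enantiomer, converts it into the tricyclic bromo enol ether (3R,5S,8S,9S,10R)-3-bromo-8,13-epoxy-14,15-dinorlabd-12-ene F3. Dilute aqueous HCl in THF opens the enol ether to (3R,5S,8S,9S,10R)-3-bromo-8-hydroxy-14,15-dinorlabdan-13-one F4. Ph3P=CH2 in THF gives (3R,5S,8S,9S,10R)-3-bromo-14,15-dinorlabd-13(16)-en-8-ol F5. KH and allyl bromide in THF give (3R,5S,8S,9S,10R)-8-allyloxy-3-bromo-14,15-dinorlabd-13(16)-ene F6. Second-generation Hoveyda–Grubbs catalyst in hot toluene at high dilution then closes the trisubstituted ring olefin, which can only be Z, and delivers 10.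

Step 5 is the second risk. The facial preference rests on a conformational argument for a medium ring and could be reversed. The fallback sets out from 10 and comes back at 11. It inverts the facial outcome through a bromohydrin. NBS in aqueous THF adds Br+ to the accessible face and water anti at the tertiary C13, giving (3R,5S,8S,9S,10R,13S,14S)-3,14-dibromo-8,15-epoxylabdan-13-ol F7. K2CO3 in MeOH closes the oxirane by intramolecular SN2 displacement of the C14 bromide, so the oxygen ends on the face opposite to the electrophile's attack, giving 11.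

Step 1 is the third risk. The one-flask dianion alkylation and acylation can suffer SN2′ attack, double alkylation or incomplete acylation. The fallback sets out from 1 and comes back at 7, bypassing 5 and 6. It builds the 2Z olefin by stereoretentive substitution of an enol triflate instead of carbocupration. The dianion of methyl acetoacetate (NaH, then n-BuLi, THF, 0 °C) is alkylated at its terminal carbon by 1 to give methyl (6E,10E)-7,11,15-trimethyl-3-oxohexadeca-6,10,14-trienoate F8. Tf2O with aqueous Me4NOH in toluene gives the non-chelated enol triflate methyl (2E,6E,10E)-7,11,15-trimethyl-3-(trifluoromethylsulfonyloxy)hexadeca-2,6,10,14-tetraenoate F9, with the triflate trans to the ester. Me2CuLi in THF at −78 °C replaces the triflate by methyl with retention and gives 7.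

**Further compounds**
F1 | step 4 | ethyl (4E,8E)-2-acetyl-5,9,13-trimethyltetradeca-4,8,12-trienoate | CC(C)=CCC/C(C)=C/CC/C(C)=C/CC(C(C)=O)C(=O)OCC
F2 | step 4 | (5E,9E)-6,10,14-trimethylpentadeca-5,9,13-trien-2-one (farnesylacetone) | CC(C)=CCC/C(C)=C/CC/C(C)=C/CCC(C)=O
F3 | step 4 | (3R,5S,8S,9S,10R)-3-bromo-8,13-epoxy-14,15-dinorlabd-12-ene | CC1(C)[C@H](Br)CC[C@]2(C)[C@@H]1CC[C@]1(C)OC(C)=CC[C@@H]21
F4 | step 4 | (3R,5S,8S,9S,10R)-3-bromo-8-hydroxy-14,15-dinorlabdan-13-one | CC1(C)[C@H](Br)CC[C@]2(C)[C@@H]1CC[C@](C)(O)[C@H]2CCC(C)=O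
F5 | step 4 | (3R,5S,8S,9S,10R)-3-bromo-14,15-dinorlabd-13(16)-en-8-ol | CC1(C)[C@H](Br)CC[C@]2(C)[C@@H]1CC[C@](C)(O)[C@H]2CCC(C)=C
F6 | step 4 | (3R,5S,8S,9S,10R)-8-allyloxy-3-bromo-14,15-dinorlabd-13(16)-ene | CC1(C)[C@H](Br)CC[C@]2(C)[C@@H]1CC[C@](C)(OCC=C)[C@H]2CCC(C)=C
F7 | step 5 | (3R,5S,8S,9S,10R,13S,14S)-3,14-dibromo-8,15-epoxylabdan-13-ol | CC1(C)[C@H](Br)CC[C@]2(C)[C@@H]1CC[C@]1(C)OC[C@H](Br)[C@@](C)(O)CC[C@@H]21
F8 | step 1 | methyl (6E,10E)-7,11,15-trimethyl-3-oxohexadeca-6,10,14-trienoate | CC(C)=CCC/C(C)=C/CC/C(C)=C/CCC(=O)CC(=O)OC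
F9 | step 1 | methyl (2E,6E,10E)-7,11,15-trimethyl-3-(trifluoromethylsulfonyloxy)hexadeca-2,6,10,14-tetraenoate | CC(C)=CCC/C(C)=C/CC/C(C)=C/CC/C(OS(=O)(=O)C(F)(F)F)=C\C(=O)OC
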